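I started from amounts: the new flask takes 0.25 M each of Q and J, 0.750 M of G, which enters the solution as L, and 50 mM of D, and I wanted to know what stands in it after 2.0 h.

in all of them: D 50 mM

| flask | Q | J | G | remark | time |
|---|---|---|---|---|---|
| north | 0.25 M | 0.25 M | 1 M | run made earlier |  |
| south-east | 0.25 M | 0.25 M | 1.7 M | run made earlier |  |
| south | 0.50 M | 0.50 M | 0.75 M | run made earlier |  |
| flask | 0.25 M | 0.25 M | 0.750 M |  | 2.0 h |

| run | time / min | E / % | Z / % | Q / % |
|---|---|---|---|---|
| north | 30.0 | 37.6 | 8.0 | 4.6 |
| north | 60.0 | 32.9 | 18.5 | 0.7 |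
| north | 90.0 | 30.0 | 24.7 | 0.9 |
| north | 120 | 29.0 | 26.8 | 0 |
| south-east | 15.0 | 27.6 | 1.5 | 19.6 |
| south-east | 40.0 | 37.7 | 12.9 | 0.9 |
| south-east | 80.0 | 31.3 | 22.7 | 1.0 |
| south-east | 120 | 27.7 | 28.6 | 0 |
| south | 10.0 | 17.7 | 1.0 | 29.1 |
| south | 20.0 | 34.7 | 5.8 | 13.1 |
| south | 50.0 | 37.3 | 15.8 | 0.7 |
| south | 120 | 28.9 | 25.8 | 0.9 |

(standard deviation of a reading: 1 percentage point)

- excess of E over Z in the product at 2.5 min
- excess of E over Z in the product at 2.0 h
- part of the Q and J charged together that has reacted at 2.0 h

Read row against row, these runs showed which concentration sets the order of the rate. The south-east run, with 1.7 M of G, held 19.6% Q at 15.0 min. The south run, with 0.75 M of G and twice the Q, held 29.1% at 10.0 min and 13.1% at 20.0 min, and the geometric mean of those two, 19.5%, matches the south-east reading. So the share of Q lost followed neither the G charge nor the starting [Q], and I took [L] to stand at one level in these runs, which makes the loss pseudo-first-order.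

The last rows spoke for J. E and Z together read 55.8%, 56.3% and 54.7%, on average 55.6%. Q, half of the charge, read 0%, 0% and 0.9% in those rows, so I counted that half as reacted, and what E and Z hold above it is J that reacted. From this I carried the J constant, the first-order loss of J averaged over a whole run at 50 mM of D: 9.90 × 10⁻⁴ min⁻¹.

The new flask needs about 0.278 M of L, less than its 0.750 M of G. So I reckoned that J keeps 88.8% of its charge and that 55.6% of Q and J together reacts.

The forecast gave 96%, 2.5% and 56%, on the ground that the rate “does not depend on the G charge”.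

The flask gave 95.9%, 3.67% and 55.7%, and the forecast held on each.

    L + X + Q → X + E (k = 0.286 M⁻² s⁻¹)
    L + X + J → X + Z (k = 0.00296 M⁻² s⁻¹)
    G ⇌ L, rate k3*(cs3 - [L]) while solid is left; crystals form when [L] > cs3 (solubility = 0.120 M, k = 0.146 s⁻¹)
    E ⇌ Z (k = 2.06 × 10⁻⁴ s⁻¹)
    D → X (k = 0.00242 s⁻¹)

In this flask [L] stood at 0.120 M at 2.00 h, with 46.9% of the G charge undissolved, and 89% of the J charged was left, against my 88.8%. The scheme has X to the first power in the step of J, so for the neighbouring flask with 0.20 M of D I scaled the J constant to 0.00396 min⁻¹, which leaves 31.1% J in percent of Q and J together. That neighbouring flask held 30.9% J at 2.00 h, with [L] at 0.120 M. There 69.1% had reacted, and Z led, the excess of E over Z standing at −4.01%.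

The readings were computed on assumed constants, noise included.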